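**Retrosynthetic overview**
1. Target 23 ⇒ pentabenzyl ether 22 (global hydrogenolysis last); ring C of unit A ⇒ 2'-hydroxychalcone 20 by I2/DMSO oxidative cyclisation.
2. Key C–C bond (the future C2–C3 of unit A): intermolecular Claisen–Schmidt aldol condensation of biaryl aldehyde 18 with acetophenone 11.
3. Biaryl bond (chromane C8 to flavone C8): Suzuki coupling of chromane boronate 9 with 8-iodoflavone 17.
4. 17 ⇒ tri-O-benzylapigenin 16 ⇒ chalcone 14 from 11 + 4-(benzyloxy)benzaldehyde 12; 9 ⇒ 4-hydroxybenzaldehyde via propargyl ether, Claisen rearrangement, hydrogenation, bromination, borylation.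
5. Ring order: dimethylpyran ring of the chromane, then ring C of unit B, then biaryl union, then ring C of unit A.

Unit A is the flavone bound through its C2 to chromane C6. Unit B is the apigenin bound through its C8 to chromane C8.

Assumption: the SMILES has no stereocentre and no defined axis (the tri-ortho-substituted biaryl is taken as freely rotating), so the target is a single achiral compound and no asymmetric step is needed.

**Chromane fragment**

Step 1
Reactants: 1 4-hydroxybenzaldehyde; 2 3-chloro-3-methylbut-1-yne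
Product: 3 4-[(2-methylbut-3-yn-2-yl)oxy]benzaldehyde
Conditions: K2CO3 (2 equiv), KI (0.2 equiv), CuI (2 mol%), acetone, reflux, 24 h
Reagents that add atoms: none
Why: Copper-assisted Williamson-type O-propargylation, in which the phenoxide of 1 (acidified by the para-formyl group) captures the tertiary propargylic electrophile from 2, a standard entry to aryl 1,1-dimethylpropargyl ethers.

Step 2
Reactants: 3 4-[(2-methylbut-3-yn-2-yl)oxy]benzaldehyde
Product: 6 2,2-dimethyl-2H-chromene-6-carbaldehyde, via allenylphenol 4 (not isolated), via ortho-quinone methide 5 (not isolated)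
Conditions: N,N-diethylaniline, 190 °C, 3 h
Reagents that add atoms: none
Why: Thermal aromatic propargyl Claisen rearrangement gives allenylphenol 4, a 1,5-hydrogen shift gives ortho-quinone methide 5 and oxa-6π electrocyclisation closes the pyran ring; the two ortho positions of 3 are equivalent and no stereocentre forms.

Step 3
Reactants: 6 2,2-dimethyl-2H-chromene-6-carbaldehyde
Product: 7 2,2-dimethylchromane-6-carbaldehyde
Conditions: H2 (1 atm), 10% Pd/C, EtOAc, rt, stopped after 1 equiv H2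
Reagents that add atoms: none
Why: Catalytic hydrogenation of the styrene-type cis C3=C4 bond over Pd/C is much faster than reduction of the aryl aldehyde in EtOAc at 1 atm, and no stereocentre arises because C2 carries two methyl groups.

Step 4
Reactants: 7 2,2-dimethylchromane-6-carbaldehyde
Product: 8 8-bromo-2,2-dimethylchromane-6-carbaldehyde
Conditions: Br2 (1.1 equiv), NaOAc (1.5 equiv), AcOH, rt, 6 h
Reagents that add atoms: bromine, BrBr
Why: Electrophilic aromatic bromination goes to C8, the only position activated by the ring oxygen (ortho; the para position carries CHO) and also meta to the formyl group, as in the bromination of 4-alkoxybenzaldehydes.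

Step 5
Reactants: 8 8-bromo-2,2-dimethylchromane-6-carbaldehyde
Product: 9 2,2-dimethyl-8-(4,4,5,5-tetramethyl-1,3,2-dioxaborolan-2-yl)chromane-6-carbaldehyde
Conditions: B2pin2 (1.2 equiv), Pd(dppf)Cl2 (3 mol%), KOAc (3 equiv), 1,4-dioxane, 90 °C, 12 h
Reagents that add atoms: bis(pinacolato)diboron, CC1(C)OB(OC1(C)C)B1OC(C)(C)C(C)(C)O1
Why: Miyaura borylation (oxidative addition of the aryl bromide, acetate-assisted transmetalation, reductive elimination) tolerates the aldehyde, and KOAc is too weak a base to trigger Suzuki homocoupling.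

**Iodoflavone fragment (unit B)**

Step 6
Reactants: 10 1-(2,4,6-trihydroxyphenyl)ethan-1-one
Product: 11 1-[2,4-bis(benzyloxy)-6-hydroxyphenyl]ethan-1-one
Conditions: BnBr (2.1 equiv), K2CO3 (2.2 equiv), DMF, rt, 16 h
Reagents that add atoms: benzyl bromide, BrCc1ccccc1
Why: Chemoselective Williamson etherification benzylates the para OH and one ortho OH, while the remaining ortho OH is locked in a strong hydrogen bond to the acetyl carbonyl and stays free.

Step 7
Reactants: 11 1-[2,4-bis(benzyloxy)-6-hydroxyphenyl]ethan-1-one; 12 4-(benzyloxy)benzaldehyde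
Product: 14 (E)-1-[2,4-bis(benzyloxy)-6-hydroxyphenyl]-3-[4-(benzyloxy)phenyl]prop-2-en-1-one, via aldol adduct 13 (not isolated)
Conditions: KOH (50% aq, 10 equiv), EtOH/THF 3:1, rt, 48 h; then 1 M HCl
Reagents that add atoms: none
Why: Intermolecular Claisen–Schmidt aldol condensation, in which the enolate of 11 adds to non-enolisable 12 to give racemic aldol 13 and E1cB dehydration gives the thermodynamic E-chalcone; benzyl ethers are stable to KOH.

Step 8
Reactants: 14 (E)-1-[2,4-bis(benzyloxy)-6-hydroxyphenyl]-3-[4-(benzyloxy)phenyl]prop-2-en-1-one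
Product: 16 5,7-bis(benzyloxy)-2-[4-(benzyloxy)phenyl]-4H-chromen-4-one, via flavanone 15 (not isolated)
Conditions: I2 (10 mol%), DMSO, 130 °C, 3 h
Reagents that add atoms: none
Why: I2/DMSO oxidative cyclisation, in which oxa-Michael closure gives racemic flavanone 15 and I2 dehydrogenates it with DMSO as terminal oxidant, so the transient C2 stereocentre disappears.

Step 9
Reactants: 16 5,7-bis(benzyloxy)-2-[4-(benzyloxy)phenyl]-4H-chromen-4-one
Product: 17 5,7-bis(benzyloxy)-2-[4-(benzyloxy)phenyl]-8-iodo-4H-chromen-4-one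
Conditions: NIS (1.05 equiv), CF3CO2H (0.3 equiv), CH2Cl2/MeCN 1:1, 0 °C to rt, dark
Reagents that add atoms: N-iodosuccinimide, O=C1CCC(=O)N1I
Why: Electrophilic aromatic iodination of ring A, where 5,7-dialkoxyflavones with an alkylated 5-oxygen react at C8 (para to the 5-alkoxy group, flanked by one benzyloxy group) in preference to C6 (between two benzyloxy groups); the position is confirmed by HMBC before use.

**Union and end game**

Step 10
Reactants: 9 2,2-dimethyl-8-(4,4,5,5-tetramethyl-1,3,2-dioxaborolan-2-yl)chromane-6-carbaldehyde; 17 5,7-bis(benzyloxy)-2-[4-(benzyloxy)phenyl]-8-iodo-4H-chromen-4-one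
Product: 18 8-{5,7-bis(benzyloxy)-2-[4-(benzyloxy)phenyl]-4-oxo-4H-chromen-8-yl}-2,2-dimethylchromane-6-carbaldehyde
Conditions: 9 (1.3 equiv), Pd(OAc)2 (5 mol%), SPhos (10 mol%), K3PO4 (3 equiv), toluene/H2O 10:1, 90 °C, 16 h
Reagents that add atoms: none
Why: Suzuki–Miyaura cross-coupling, in which the bulky electron-rich phosphine SPhos supports oxidative addition into the hindered C8–I bond and reductive elimination of the tri-ortho-substituted biaryl, with the steric load on the halide partner to limit protodeboronation; the axis needs no stereocontrol.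

Step 11
Reactants: 18 8-{5,7-bis(benzyloxy)-2-[4-(benzyloxy)phenyl]-4-oxo-4H-chromen-8-yl}-2,2-dimethylchromane-6-carbaldehyde; 11 1-[2,4-bis(benzyloxy)-6-hydroxyphenyl]ethan-1-one
Product: 20 (E)-3-(8-{5,7-bis(benzyloxy)-2-[4-(benzyloxy)phenyl]-4-oxo-4H-chromen-8-yl}-2,2-dimethylchroman-6-yl)-1-[2,4-bis(benzyloxy)-6-hydroxyphenyl]prop-2-en-1-one, via aldol adduct 19 (not isolated)
Conditions: 11 (1.5 equiv), KOH (50% aq, 10 equiv), THF/EtOH 1:1, rt to 40 °C, 48–72 h; then 1 M HCl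
Reagents that add atoms: none
Why: Key intermolecular Claisen–Schmidt aldol condensation, in which the enolate of 11 adds to the unhindered, non-enolisable aryl aldehyde of 18 to give racemic aldol 19 and E1cB dehydration gives the E-chalcone, forming the bond that becomes C2–C3 of unit A; the existing flavone and the benzyl ethers survive hydroxide at this temperature.

Step 12
Reactants: 20 (E)-3-(8-{5,7-bis(benzyloxy)-2-[4-(benzyloxy)phenyl]-4-oxo-4H-chromen-8-yl}-2,2-dimethylchroman-6-yl)-1-[2,4-bis(benzyloxy)-6-hydroxyphenyl]prop-2-en-1-one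
Product: 22 5,7-bis(benzyloxy)-8-{6-[5,7-bis(benzyloxy)-4-oxo-4H-chromen-2-yl]-2,2-dimethylchroman-8-yl}-2-[4-(benzyloxy)phenyl]-4H-chromen-4-one, via flavanone 21 (not isolated)
Conditions: I2 (10 mol%), DMSO, 130 °C, 3–5 h
Reagents that add atoms: none
Why: I2/DMSO oxidative cyclisation as in step 8 (oxa-Michael closure to racemic flavanone 21, then dehydrogenation with DMSO as terminal oxidant) builds ring C of unit A; the chromane, the existing flavone and the benzyl ethers tolerate catalytic I2.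

Step 13
Reactants: 22 5,7-bis(benzyloxy)-8-{6-[5,7-bis(benzyloxy)-4-oxo-4H-chromen-2-yl]-2,2-dimethylchroman-8-yl}-2-[4-(benzyloxy)phenyl]-4H-chromen-4-one
Product: 23 8-[6-(5,7-dihydroxy-4-oxo-4H-chromen-2-yl)-2,2-dimethylchroman-8-yl]-5,7-dihydroxy-2-(4-hydroxyphenyl)-4H-chromen-4-one
Conditions: H2 (1 atm), 10% Pd/C, THF/MeOH 1:1, rt
Reagents that add atoms: none
Why: Hydrogenolysis of the five aryl benzyl ethers over Pd/C at 1 atm and room temperature is far faster than reduction of the flavone C2=C3 bonds and leaves the chromane ether untouched, giving the achiral target.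

**Compound list**
1 | 4-hydroxybenzaldehyde | O=Cc1ccc(O)cc1 | starting material
2 | 3-chloro-3-methylbut-1-yne | C#CC(C)(C)Cl | starting material
3 | 4-[(2-methylbut-3-yn-2-yl)oxy]benzaldehyde | C#CC(C)(C)Oc1ccc(C=O)cc1 | intermediate
4 | 4-hydroxy-3-(3-methylbuta-1,2-dien-1-yl)benzaldehyde (allenylphenol) | CC(C)=C=Cc1cc(C=O)ccc1O | intermediate
5 | 3-(3-methylbut-2-en-1-ylidene)-4-oxocyclohexa-1,5-diene-1-carbaldehyde (ortho-quinone methide) | O=C1C=CC(C=O)=CC1=CC=C(C)C | intermediate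
6 | 2,2-dimethyl-2H-chromene-6-carbaldehyde | CC1(C)C=Cc2cc(C=O)ccc2O1 | intermediate
7 | 2,2-dimethylchromane-6-carbaldehyde | CC1(C)CCc2cc(C=O)ccc2O1 | intermediate
8 | 8-bromo-2,2-dimethylchromane-6-carbaldehyde | CC1(C)CCc2cc(C=O)cc(Br)c2O1 | intermediate
9 | 2,2-dimethyl-8-(4,4,5,5-tetramethyl-1,3,2-dioxaborolan-2-yl)chromane-6-carbaldehyde | CC1(C)CCc2cc(C=O)cc(B3OC(C)(C)C(C)(C)O3)c2O1 | intermediate
10 | 1-(2,4,6-trihydroxyphenyl)ethan-1-one | CC(=O)c1c(O)cc(O)cc1O | starting material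
11 | 1-[2,4-bis(benzyloxy)-6-hydroxyphenyl]ethan-1-one | CC(=O)c1c(O)cc(OCc2ccccc2)cc1OCc1ccccc1 | intermediate
12 | 4-(benzyloxy)benzaldehyde | O=Cc1ccc(OCc2ccccc2)cc1 | starting material
13 | 1-[2,4-bis(benzyloxy)-6-hydroxyphenyl]-3-[4-(benzyloxy)phenyl]-3-hydroxypropan-1-one (racemic aldol adduct) | O=C(CC(O)c1ccc(OCc2ccccc2)cc1)c1c(O)cc(OCc2ccccc2)cc1OCc1ccccc1 | intermediate
14 | (E)-1-[2,4-bis(benzyloxy)-6-hydroxyphenyl]-3-[4-(benzyloxy)phenyl]prop-2-en-1-one | O=C(/C=C/c1ccc(OCc2ccccc2)cc1)c1c(O)cc(OCc2ccccc2)cc1OCc1ccccc1 | intermediate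
15 | 5,7-bis(benzyloxy)-2-[4-(benzyloxy)phenyl]chroman-4-one (racemic flavanone) | O=C1CC(c2ccc(OCc3ccccc3)cc2)Oc2cc(OCc3ccccc3)cc(OCc3ccccc3)c12 | intermediate
16 | 5,7-bis(benzyloxy)-2-[4-(benzyloxy)phenyl]-4H-chromen-4-one | O=c1cc(-c2ccc(OCc3ccccc3)cc2)oc2cc(OCc3ccccc3)cc(OCc3ccccc3)c12 | intermediate
17 | 5,7-bis(benzyloxy)-2-[4-(benzyloxy)phenyl]-8-iodo-4H-chromen-4-one | O=c1cc(-c2ccc(OCc3ccccc3)cc2)oc2c(I)c(OCc3ccccc3)cc(OCc3ccccc3)c12 | intermediate
18 | 8-{5,7-bis(benzyloxy)-2-[4-(benzyloxy)phenyl]-4-oxo-4H-chromen-8-yl}-2,2-dimethylchromane-6-carbaldehyde | CC1(C)CCc2cc(C=O)cc(-c3c(OCc4ccccc4)cc(OCc4ccccc4)c4c(=O)cc(-c5ccc(OCc6ccccc6)cc5)oc34)c2O1 | intermediate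
19 | 3-(8-{5,7-bis(benzyloxy)-2-[4-(benzyloxy)phenyl]-4-oxo-4H-chromen-8-yl}-2,2-dimethylchroman-6-yl)-1-[2,4-bis(benzyloxy)-6-hydroxyphenyl]-3-hydroxypropan-1-one (racemic aldol adduct) | CC1(C)CCc2cc(C(O)CC(=O)c3c(O)cc(OCc4ccccc4)cc3OCc3ccccc3)cc(-c3c(OCc4ccccc4)cc(OCc4ccccc4)c4c(=O)cc(-c5ccc(OCc6ccccc6)cc5)oc34)c2O1 | intermediate
20 | (E)-3-(8-{5,7-bis(benzyloxy)-2-[4-(benzyloxy)phenyl]-4-oxo-4H-chromen-8-yl}-2,2-dimethylchroman-6-yl)-1-[2,4-bis(benzyloxy)-6-hydroxyphenyl]prop-2-en-1-one | CC1(C)CCc2cc(/C=C/C(=O)c3c(O)cc(OCc4ccccc4)cc3OCc3ccccc3)cc(-c3c(OCc4ccccc4)cc(OCc4ccccc4)c4c(=O)cc(-c5ccc(OCc6ccccc6)cc5)oc34)c2O1 | intermediate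
21 | 5,7-bis(benzyloxy)-2-(8-{5,7-bis(benzyloxy)-2-[4-(benzyloxy)phenyl]-4-oxo-4H-chromen-8-yl}-2,2-dimethylchroman-6-yl)chroman-4-one (racemic flavanone) | CC1(C)CCc2cc(C3CC(=O)c4c(OCc5ccccc5)cc(OCc5ccccc5)cc4O3)cc(-c3c(OCc4ccccc4)cc(OCc4ccccc4)c4c(=O)cc(-c5ccc(OCc6ccccc6)cc5)oc34)c2O1 | intermediate
22 | 5,7-bis(benzyloxy)-8-{6-[5,7-bis(benzyloxy)-4-oxo-4H-chromen-2-yl]-2,2-dimethylchroman-8-yl}-2-[4-(benzyloxy)phenyl]-4H-chromen-4-one | CC1(C)CCc2cc(-c3cc(=O)c4c(OCc5ccccc5)cc(OCc5ccccc5)cc4o3)cc(-c3c(OCc4ccccc4)cc(OCc4ccccc4)c4c(=O)cc(-c5ccc(OCc6ccccc6)cc5)oc34)c2O1 | intermediate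
23 | 8-[6-(5,7-dihydroxy-4-oxo-4H-chromen-2-yl)-2,2-dimethylchroman-8-yl]-5,7-dihydroxy-2-(4-hydroxyphenyl)-4H-chromen-4-one | CC1(C)CCc2cc(-c3cc(=O)c4c(O)cc(O)cc4o3)cc(-c3c(O)cc(O)c4c(=O)cc(-c5ccc(O)cc5)oc34)c2O1 | target

**Totals**
Total step count: 13 (steps 1–5 chromane fragment, steps 6–9 iodoflavone fragment, steps 10–13 union and end game; 11 is made once and used in steps 7 and 11).
Longest linear sequence: 9 steps (1, 2, 3, 4, 5, 10, 11, 12, 13).

**Three steps most likely to fail, with fallbacks**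

Step 9 (C8 against C6 iodination of 16). The fallback sets out from 11 and comes back at 17. It places the iodine before the pyranone exists, where the free chelated phenol directs the halogen to its own ortho position. Benzyltrimethylammonium dichloroiodate with CaCO3 in CH2Cl2/MeOH converts 11 into 1-[4,6-bis(benzyloxy)-2-hydroxy-3-iodophenyl]ethan-1-one F1, whose regiochemistry is checked by HMBC at this small-molecule stage. Claisen–Schmidt condensation of F1 with 12 (KOH, EtOH/THF, rt) passes through the aldol adduct 1-[4,6-bis(benzyloxy)-2-hydroxy-3-iodophenyl]-3-[4-(benzyloxy)phenyl]-3-hydroxypropan-1-one F2 to the chalcone (E)-1-[4,6-bis(benzyloxy)-2-hydroxy-3-iodophenyl]-3-[4-(benzyloxy)phenyl]prop-2-en-1-one F3. Catalytic I2 in DMSO at 130 °C closes F3 through the flavanone 5,7-bis(benzyloxy)-2-[4-(benzyloxy)phenyl]-8-iodochroman-4-one F4 to 17. The iodine must end at C8 because the only free OH available for ring closure is the one next to it.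

Step 10 (hindered Suzuki coupling; protodeboronation of 9 or reduction of 17). The fallback sets out from 8 and comes back at 18. It changes the nucleophile from boron to tin and bypasses 9. Heating 8 with Me3SnSnMe3 and Pd(PPh3)4 in toluene at 100 °C gives 2,2-dimethyl-8-(trimethylstannyl)chromane-6-carbaldehyde F5. F5 is coupled with 17 under copper- and fluoride-promoted Stille conditions (Pd(PPh3)4, CuI, CsF, DMF, 45 °C) to give 18. No aqueous base is present, so protodeboronation is not possible, and the CuI-assisted transmetalation tolerates ortho substitution.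

Step 11 (aldol on a large, poorly soluble aldehyde carrying a hydroxide-sensitive flavone). The fallback sets out from 18 and comes back at 22, bypassing 20. It replaces aldol plus oxidation by an intermolecular Claisen-type acylation at the carboxylic acid oxidation level. Pinnick oxidation of 18 (NaClO2, NaH2PO4, 2-methylbut-2-ene, t-BuOH/THF/H2O) gives 8-{5,7-bis(benzyloxy)-2-[4-(benzyloxy)phenyl]-4-oxo-4H-chromen-8-yl}-2,2-dimethylchromane-6-carboxylic acid F6. Oxalyl chloride with catalytic DMF in CH2Cl2 converts it into 8-{5,7-bis(benzyloxy)-2-[4-(benzyloxy)phenyl]-4-oxo-4H-chromen-8-yl}-2,2-dimethylchromane-6-carbonyl chloride F7. The lithium dianion of 11 (LiN(SiMe3)2, 3 equiv, THF, −78 °C) is C-acylated by F7 to give 1-(8-{5,7-bis(benzyloxy)-2-[4-(benzyloxy)phenyl]-4-oxo-4H-chromen-8-yl}-2,2-dimethylchroman-6-yl)-3-[2,4-bis(benzyloxy)-6-hydroxyphenyl]propane-1,3-dione F8. TsOH·H2O in toluene at 90 °C cyclodehydrates F8 to 22. This path uses neither hydroxide nor an oxidative ring closure.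

**Further compounds**
F1 | step 9 | 1-[4,6-bis(benzyloxy)-2-hydroxy-3-iodophenyl]ethan-1-one | CC(=O)c1c(O)c(I)c(OCc2ccccc2)cc1OCc1ccccc1
F2 | step 9 | 1-[4,6-bis(benzyloxy)-2-hydroxy-3-iodophenyl]-3-[4-(benzyloxy)phenyl]-3-hydroxypropan-1-one | O=C(CC(O)c1ccc(OCc2ccccc2)cc1)c1c(O)c(I)c(OCc2ccccc2)cc1OCc1ccccc1
F3 | step 9 | (E)-1-[4,6-bis(benzyloxy)-2-hydroxy-3-iodophenyl]-3-[4-(benzyloxy)phenyl]prop-2-en-1-one | O=C(/C=C/c1ccc(OCc2ccccc2)cc1)c1c(O)c(I)c(OCc2ccccc2)cc1OCc1ccccc1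
F4 | step 9 | 5,7-bis(benzyloxy)-2-[4-(benzyloxy)phenyl]-8-iodochroman-4-one | O=C1CC(c2ccc(OCc3ccccc3)cc2)Oc2c(I)c(OCc3ccccc3)cc(OCc3ccccc3)c12
F5 | step 10 | 2,2-dimethyl-8-(trimethylstannyl)chromane-6-carbaldehyde | CC1(C)CCc2cc(C=O)cc([Sn](C)(C)C)c2O1
F6 | step 11 | 8-{5,7-bis(benzyloxy)-2-[4-(benzyloxy)phenyl]-4-oxo-4H-chromen-8-yl}-2,2-dimethylchromane-6-carboxylic acid | CC1(C)CCc2cc(C(=O)O)cc(-c3c(OCc4ccccc4)cc(OCc4ccccc4)c4c(=O)cc(-c5ccc(OCc6ccccc6)cc5)oc34)c2O1
F7 | step 11 | 8-{5,7-bis(benzyloxy)-2-[4-(benzyloxy)phenyl]-4-oxo-4H-chromen-8-yl}-2,2-dimethylchromane-6-carbonyl chloride | CC1(C)CCc2cc(C(=O)Cl)cc(-c3c(OCc4ccccc4)cc(OCc4ccccc4)c4c(=O)cc(-c5ccc(OCc6ccccc6)cc5)oc34)c2O1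
F8 | step 11 | 1-(8-{5,7-bis(benzyloxy)-2-[4-(benzyloxy)phenyl]-4-oxo-4H-chromen-8-yl}-2,2-dimethylchroman-6-yl)-3-[2,4-bis(benzyloxy)-6-hydroxyphenyl]propane-1,3-dione | CC1(C)CCc2cc(C(=O)CC(=O)c3c(O)cc(OCc4ccccc4)cc3OCc3ccccc3)cc(-c3c(OCc4ccccc4)cc(OCc4ccccc4)c4c(=O)cc(-c5ccc(OCc6ccccc6)cc5)oc34)c2O1
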